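If a charge of catalyst can carry out a fixed number of rounds, the target in a flask is a matter of bookkeeping, so I kept the books on the starting material.

common to all: second substrate 0.115 M; coupling partner 0.276 M

| run | starting material | free catalyst | remark | time |
|---|---|---|---|---|
| dawn | 0.10 M (fed, over 2.0 h) | 3.9 mM | run made earlier |  |
| ash | 0.10 M (fed, over 2.0 h) | 5.8 mM |  | 30 h |
| oak | 0.15 M (fed, over 2.0 h) | 5.8 mM |  | 30 h |
| maple | 0.25 M (fed, over 2.0 h) | 5.8 mM |  | 30 h |
| alder | 0.30 M (fed, over 2.0 h) | 5.8 mM |  | 30 h |
| cedar | 0.50 M (fed, over 2.0 h) | 5.8 mM |  | 30 h |

dawn run (percent of the starting material charged)

| time / h | target / % |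
|---|---|
| 1.00 | 2 |
| 2.50 | 4 |
| 5.00 | 10 |
| 8.00 | 17 |
| 10.0 | 15 |

(scatter of a reading: 1.5 percentage points)

- "hardly changes" means that all values lie within two and a half points (for a concentration: within two and a half percent of the largest)
- percentages count the whole charge, also what has not yet gone in
- no earlier run changes the charge of free catalyst; that part of a forecast is a guess

- amount of target at the end, in percent of the starting material charged for ash, oak, maple, alder, cedar, in this order
- the course of these numbers from the first flask to the last (rises, then falls / rises all the way / falls, then rises / hardly changes / falls all the way)

The dawn ledger opened with 0.10 M of starting material, fed in over 2.0 h. The target entry read 17% at 8.00 h and 15% at 10.0 h, a gap of 2 percentage points against a scatter of 1.5 points, so I read one plateau near 16.0%. I booked the remaining 84.0% as unreacted starting material and took the plateau for a stopped catalyst. My turnover number came to 4.10: moles of target at the plateau per mole of free catalyst charged.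

I carried it to ash, where 5.8 mM of catalyst stood in the flask; that step was a guess, since no earlier run changes the catalyst charge. In ash the starting material is the limiting reagent, 0.10 M against 0.276 M of coupling partner. My ledger for ash entered 23.8% as target and closed with 76.2% as starting material. For cedar, the same catalyst spread over 0.50 M gave 4.76% as target and 95.2% as starting material.

The forecast gave 28%, 19%, 11%, 9% and 6%, a course that falls all the way, on the ground that “Extra starting material then adds nothing”. Its figures for ash and cedar stood above mine, though the course was the same.

The flasks gave 31.4%, 29.2%, 24.9%, 23.1% and 17.4%, a course that falls all the way.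

    starting material + free catalyst ⇌ catalyst intermediate A (K = 7.10 /M, k = 0.0270 /M/s)
    coupling partner + catalyst intermediate A ⇌ free catalyst + target (K = 0.360, k = 0.00220 /M/s)
    second substrate + free catalyst ⇌ catalyst intermediate B (K = 3.40 /M, k = 0.0130 /M/s)
    coupling partner + catalyst intermediate B → free catalyst + second product (k = 0.00230 /M/s)
    starting material + free catalyst → spent catalyst (k = 1.10 × 10⁻⁴ /M/s)

The course agreed, but the counts parted: ash stood at 5.41 moles of target per mole of free catalyst charged and cedar at 15.0, both above my 4.10. At 30.0 h ash still held 65.4% of its starting material with 36.6% of its catalyst free, and its books closed short of the charge because catalyst intermediate A returned to starting material and free catalyst. With that return taken away, ash reached 95.0% of target instead of 31.4%.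

The earlier runs and the new flask stem from a simulated flask from invented constants; noise was put on by code.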